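If target turns on into over-reaction product at a steady pace of its own, then the over-reaction product made is the target standing in the flask, taken over the time, divided by one number: the life of target, the time in which a standing amount of target makes its own amount of over-reaction product. This is a consecutive loss, first order in target.

| flask | substrate | partner | precatalyst | temperature | remark | time |
|---|---|---|---|---|---|---|
| zeta | 0.54 M | 0.64 M | 8 mM | 54 °C | run made earlier |  |
| delta | 1.2 M | 0.64 M | 8 mM | 62 °C | run made earlier |  |
| alpha | 0.80 M | 0.64 M | 4 mM | 54 °C | run made earlier |  |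
| Saturday's | 0.80 M | 0.640 M | 8.0 mM | 50 °C |  | 12 min |
| Wednesday's | 0.80 M | 0.640 M | 8.0 mM |  | at 50 °C until 2.5 min, from then on at 65 °C | 12 min |
| Monday's | 0.80 M | 0.640 M | 8.0 mM | 65 °C |  | 12 min |

- zeta (time / min: target / %, over-reaction product / %): 0.500: 0, 0.1; 0.833: 0, 0; 1.33: 0, 0; 2.00: 0.8, 0; 3.00: 0.4, 0.6; 5.00: 1.9, 0.2; 8.00: 4.9, 0.5
- delta (time / min: target / %, over-reaction product / %): 0.250: 0, 0; 0.500: 0, 0; 0.667: 0.1, 0.1; 1.00: 0.2, 0.6; 1.50: 0.7, 0; 3.00: 1.4, 0; 4.00: 2.1, 0
- alpha (time / min: target / %, over-reaction product / %): 1.33: 0.4, 0; 3.00: 0, 0; 4.00: 0.9, 0.3; 6.00: 0.9, 0; 8.00: 1.6, 0.1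

(scatter of a reading: 0.3 percentage points)



1. the flask with the highest share of target in all that became target or over-reaction product ("all alike" if they lie within 1.5 percentage points) (Saturday's / Wednesday's / Monday's / all alike)
2. share of target in all that became target or over-reaction product, Saturday's
3. share of target in all that became target or over-reaction product, Wednesday's
4. share of target in all that became target or over-reaction product, Monday's

In the zeta run target rises from 1.9 % at 5.00 min to 4.9 % at 8.00 min, which is 2.58 times as much in 1.60 times the time. So target grows about as the square of the time, its average so far is a third of its last value, and over-reaction product over target equals the time over 3 lives. The last zeta reading, 0.5 % of over-reaction product, then gives a life of 26.1 min at 54 °C.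

Over-reaction product in the delta run stands at 0 % in its last reading, at 4.00 min, so I can't read the effect of warmth. I take the usual doubling of pace per 10 degrees and divide the life by 2 for 65 °C. Monday's share, the selectivity, then comes to 76.5 %.

The weak link is that single reading, with its scatter of 0.3 percentage points. The alpha run, also at 54 °C, adds target 1.6 % and over-reaction product 0.1 % at 8.00 min. Assuming the same growth and pooling both runs, I get 28.9 min, and this life of target is what I carry. Hot, it is 14.4 min. I commit to 87.8 % for Saturday's, leaving the life uncorrected for the cooler bath; 82.0 % for Wednesday's, counting the hot time; and 78.3 % for Monday's.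

The forecast names Saturday's, with 94 % (86 % to 99 %) there, 88 % (75 % to 97 %) for Wednesday's and 87 % (73 % to 97 %) for Monday's, holding that “the hotter, further-advanced flasks lose selectivity”. My Monday's figure stands lower than its figure.

The flasks give 88.7 % for Saturday's, 57.9 % for Wednesday's and 52.6 % for Monday's, so Saturday's stands highest.

    catalyst intermediate C → free catalyst + target (k = 0.357 s⁻¹, Ea = 92.0 kJ mol⁻¹)
    catalyst intermediate B ⇌ catalyst intermediate C (K = 0.274, k = 10.5 s⁻¹, Ea = 79.0 kJ mol⁻¹, ΔH = 12.0 kJ mol⁻¹)
    target → over-reaction product (k = 4.96 × 10⁻⁴ s⁻¹, Ea = 101 kJ mol⁻¹)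
    partner + catalyst intermediate A ⇌ catalyst intermediate B (K = 1.41 M⁻¹, k = 0.556 M⁻¹ s⁻¹, Ea = 47.0 kJ mol⁻¹, ΔH = −43.0 kJ mol⁻¹)
    partner + precatalyst → free catalyst + spent reagent (k = 9.14 × 10⁻⁴ M⁻¹ s⁻¹, Ea = 68.0 kJ mol⁻¹)
    substrate + free catalyst → catalyst intermediate A (k = 0.353 M⁻¹ s⁻¹, Ea = 65.0 kJ mol⁻¹)
    (constants at 50 °C)

By the same rule, Monday's target 14.7 % and over-reaction product 13.3 % at 12.0 min give a life of 4.44 min, shorter than the 12 min of the flask and shorter than my 14.4 min. Saturday's target 3.66 % and over-reaction product 0.466 % at that time give a life of 31.4 min, longer than those 12 min, beside the 28.9 min carried from 54 °C.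

The readings were generated by integration with made-up constants; noise was put on by code.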